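**Retrosynthetic overview**
1. Target 9 comes from (S)-flavanone 8 by late oxidative demethylation of the para-dimethoxy pair of ring B; the quinone is unmasked last.
2. 8 comes from chalcone 7 by enantioselective C2–O1 bond formation (6-endo oxa-Michael), which closes ring C and sets the only stereocenter; the two phenols of 7 are equivalent, so there is no regiochemical issue.
3. 7 comes from acetophenone 4 and 2,4,5-trimethoxybenzaldehyde 5 by Claisen–Schmidt condensation.
4. 4 comes from 2',4',6'-trihydroxyacetophenone 1 by double C-methylation, then selective 4-O-methylation.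
5. Ring order: rings A and B are bought (B as a masked quinone), ring C is formed in step 4, the quinone in step 5.

**Assumptions**
- The target SMILES is read as the (2S)-flavanone (O1 > ring B carbon > C3 > H).
- The step 4 catalyst is 1-[3,5-bis(trifluoromethyl)phenyl]-3-(3,3-dimethyl-1-{[tris(4-methoxyphenyl)-λ5-phosphanylidene]amino}butan-2-yl)thiourea, SMILES COc1ccc(cc1)P(=NCC(NC(=S)Nc1cc(cc(c1)C(F)(F)F)C(F)(F)F)C(C)(C)C)(c1ccc(OC)cc1)c1ccc(OC)cc1. The structure does not show the hand of the catalyst, which is made beforehand from the tert-leucine-derived azido thiourea and P(C6H4-4-OMe)3 and is not counted as a step.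
- The facial sense in step 4 (Si attack, giving 2S) is to be checked by chiral HPLC and CD; the catalyst enantiomer that delivers it is chosen by trial.

**Route**

Step 1
Reactants: 1 2',4',6'-trihydroxyacetophenone
Product: 3 1-(2,4,6-trihydroxy-3,5-dimethylphenyl)ethan-1-one, via 2',4',6'-trihydroxy-3'-methylacetophenone 2 (not isolated)
Conditions: MeI (2.1 equiv), NaOMe (2.1 equiv), MeOH, 0 °C to rt; aq HCl work-up
Reagents that add atoms: iodomethane, CI
Why: C-alkylation of the ambident phloroglucinol phenoxide in protic methanol puts methyl on the two doubly activated ring carbons, and controlled stoichiometry limits dearomatising over-methylation (phenoxide C-alkylation).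

Step 2
Reactants: 3 1-(2,4,6-trihydroxy-3,5-dimethylphenyl)ethan-1-one
Product: 4 1-(2,6-dihydroxy-4-methoxy-3,5-dimethylphenyl)ethan-1-one
Conditions: Me2SO4 (1.05 equiv), K2CO3 (1.1 equiv), acetone, rt to 40 °C
Reagents that add atoms: dimethyl sulfate, COS(=O)(=O)OC
Why: The 4-OH, para to the acetyl group and not chelated, is the most acidic and most nucleophilic phenol, so one equivalent of electrophile methylates it selectively while the chelated 2- and 6-OH remain (Williamson ether synthesis).

Step 3
Reactants: 4 1-(2,6-dihydroxy-4-methoxy-3,5-dimethylphenyl)ethan-1-one; 5 2,4,5-trimethoxybenzaldehyde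
Product: 7 (E)-1-(2,6-dihydroxy-4-methoxy-3,5-dimethylphenyl)-3-(2,4,5-trimethoxyphenyl)prop-2-en-1-one, via aldol adduct 6 (not isolated)
Conditions: KOH (50% aq, excess), EtOH, N2, rt, 48 h; then poured into ice-cold 1 M HCl (pH 4–5, below 5 °C), filtered
Reagents that add atoms: none
Why: Claisen–Schmidt aldol condensation with E1cB dehydration gives the conjugated E-enone, and in strong base the product stays as the open-chain phenoxide, so fast cold acidification delivers the chalcone before it can ring-close.

Step 4
Reactants: 7 (E)-1-(2,6-dihydroxy-4-methoxy-3,5-dimethylphenyl)-3-(2,4,5-trimethoxyphenyl)prop-2-en-1-one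
Product: 8 (2S)-5-hydroxy-7-methoxy-6,8-dimethyl-2-(2,4,5-trimethoxyphenyl)-2,3-dihydro-4H-chromen-4-one
Conditions: ArNHC(S)NH-CH(tBu)CH2-N=P(C6H4-4-OMe)3 [Ar = 3,5-(CF3)2C6H3] (10 mol%, enantiomer giving the (2S)-flavanone), toluene/CH2Cl2 4:1, −20 °C, 48 h; AcOH quench at −20 °C; one recrystallisation
Reagents that add atoms: none
Why: Proposed new method: an enantioselective 6-endo-trig oxa-Michael ring closure of an unactivated 2',6'-dihydroxychalcone under bifunctional iminophosphorane–thiourea catalysis, in which the superbasic P=N unit deprotonates one of the two equivalent phenols to a tight aminophosphonium phenoxide ion pair while the thiourea and the remaining chelating phenol hydrogen-bond the enone carbonyl, so that the phenoxide oxygen is delivered to the Si face of C-β (giving 2S), the enolate is protonated by the aminophosphonium N–H, and the retro-reaction is suppressed because the catalyst then rests as a phenoxide too weak to re-enolise the chelated 5-hydroxyflavanone at −20 °C; the closest known reactions are iminophosphorane-catalysed oxa-Michael additions of alcohols to unsaturated esters and amides, amine–thiourea cyclisations of activated alkylidene β-ketoesters to flavanones, and the enzymatic chalcone isomerase reaction.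

Step 5
Reactants: 8 (2S)-5-hydroxy-7-methoxy-6,8-dimethyl-2-(2,4,5-trimethoxyphenyl)-2,3-dihydro-4H-chromen-4-one
Product: 9 (2S)-5-hydroxy-7-methoxy-2-(4-methoxy-3,6-dioxocyclohexa-1,4-dien-1-yl)-6,8-dimethyl-2,3-dihydro-4H-chromen-4-one
Conditions: (NH4)2Ce(NO3)6 (2.2 equiv), MeCN/H2O 2:1, 0 °C, 15 min
Reagents that add atoms: water, O
Why: Oxidative demethylation by tetravalent cerium goes through the radical cation of the 1,2,4-trioxygenated ring B, which oxidises far more easily than the acyl-deactivated, chelated ring A; water adds at the para-related methoxy carbons to give the 2-methoxy-1,4-benzoquinone, and the brief, cold, acidic conditions do not open ring C, so C2 stays S.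

**Compound list**
1 | 2',4',6'-trihydroxyacetophenone | CC(=O)c1c(O)cc(O)cc1O | starting material
2 | 2',4',6'-trihydroxy-3'-methylacetophenone (not isolated) | CC(=O)c1c(O)cc(O)c(C)c1O | intermediate
3 | 1-(2,4,6-trihydroxy-3,5-dimethylphenyl)ethan-1-one | CC(=O)c1c(O)c(C)c(O)c(C)c1O | intermediate
4 | 1-(2,6-dihydroxy-4-methoxy-3,5-dimethylphenyl)ethan-1-one | CC(=O)c1c(O)c(C)c(OC)c(C)c1O | intermediate
5 | 2,4,5-trimethoxybenzaldehyde | COc1cc(OC)c(C=O)cc1OC | starting material
6 | racemic 1-(2,6-dihydroxy-4-methoxy-3,5-dimethylphenyl)-3-hydroxy-3-(2,4,5-trimethoxyphenyl)propan-1-one (aldol adduct, not isolated) | COc1cc(OC)c(C(O)CC(=O)c2c(O)c(C)c(OC)c(C)c2O)cc1OC | intermediate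
7 | (E)-1-(2,6-dihydroxy-4-methoxy-3,5-dimethylphenyl)-3-(2,4,5-trimethoxyphenyl)prop-2-en-1-one | COc1cc(OC)c(/C=C/C(=O)c2c(O)c(C)c(OC)c(C)c2O)cc1OC | intermediate
8 | (2S)-5-hydroxy-7-methoxy-6,8-dimethyl-2-(2,4,5-trimethoxyphenyl)-2,3-dihydro-4H-chromen-4-one | COc1cc(OC)c([C@@H]2CC(=O)c3c(O)c(C)c(OC)c(C)c3O2)cc1OC | intermediate
9 | (2S)-5-hydroxy-7-methoxy-2-(4-methoxy-3,6-dioxocyclohexa-1,4-dien-1-yl)-6,8-dimethyl-2,3-dihydro-4H-chromen-4-one | COC1=CC(=O)C([C@@H]2CC(=O)c3c(O)c(C)c(OC)c(C)c3O2)=CC1=O | target

**Totals**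
Total step count: 5. Longest linear sequence: 5 steps (1 → 3 → 4 → 7 → 8 → 9).

**Steps most likely to fail, with fallbacks**

Step 4 (the proposed new ring closure). The risks are insufficient enantioselectivity, a racemic background cyclisation, or erosion by retro-oxa-Michael opening. The fallback uses known chemistry, sets out from 7 and rejoins at 8. Chalcone 7 is cyclised with NaOAc in refluxing EtOH to the racemic 5-hydroxy-7-methoxy-6,8-dimethyl-2-(2,4,5-trimethoxyphenyl)chroman-4-one F1. Preparative chiral SFC on an amylose tris(3,5-dimethylphenylcarbamate) phase (CO2/MeOH) separates it into 8 and the (2R)-flavanone F2. F2 is re-racemised to F1 with NaOAc in refluxing EtOH (ring opening to 7 and re-closure) and recycled.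

Step 5 (oxidation with (NH4)2Ce(NO3)6). The risks are competing oxidation of the ring A phenol or its ortho-methyl group, or formation of the ortho-quinone. The fallback sets out from 4 and rejoins at 9, replacing oxidative demethylation by oxidation of a phenol. Acetophenone 4 is condensed (KOH, EtOH, as in step 3) with commercial 3-(benzyloxy)-4-methoxybenzaldehyde to the benzyl-protected chalcone F3. F3 is cyclised under the step 4 conditions to the (2S)-3'-benzyloxy-4'-methoxyflavanone F4. F4 is debenzylated (H2, Pd/C, EtOAc, rt) to the (2S)-3'-hydroxy-4'-methoxyflavanone F5. F5 is oxidised with (KSO3)2NO (KH2PO4 buffer, acetone/H2O, rt; Teuber oxidation) at the free position para to the ring B phenol; the chelated 5-OH of ring A does not react, and 9 is obtained directly.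

Step 3 (Claisen–Schmidt on the unprotected 2,6-dihydroxyacetophenone). The risks are a sluggish condensation (poorly acidic polyanion, electron-rich aldehyde) and partial racemic ring closure of 7 during work-up. The fallback sets out from 4 and rejoins at 7. Acetophenone 4 is converted (NaH, MOMCl, DMF, 0 °C) into the bis(methoxymethyl) ether F6. F6 condenses readily with 5 (KOH, EtOH, rt) to the bis-MOM chalcone F7, which cannot cyclise. HCl (2 M) in MeOH/THF at rt then removes both MOM groups faster than acid-catalysed ring closure and gives 7.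

**Further compounds**
F1 | step 4 | racemic 5-hydroxy-7-methoxy-6,8-dimethyl-2-(2,4,5-trimethoxyphenyl)-2,3-dihydro-4H-chromen-4-one | COc1cc(OC)c(C2CC(=O)c3c(O)c(C)c(OC)c(C)c3O2)cc1OC
F2 | step 4 | (2R)-5-hydroxy-7-methoxy-6,8-dimethyl-2-(2,4,5-trimethoxyphenyl)-2,3-dihydro-4H-chromen-4-one | COc1cc(OC)c([C@H]2CC(=O)c3c(O)c(C)c(OC)c(C)c3O2)cc1OC
F3 | step 5 | (E)-3-[3-(benzyloxy)-4-methoxyphenyl]-1-(2,6-dihydroxy-4-methoxy-3,5-dimethylphenyl)prop-2-en-1-one | COc1ccc(/C=C/C(=O)c2c(O)c(C)c(OC)c(C)c2O)cc1OCc1ccccc1
F4 | step 5 | (2S)-2-[3-(benzyloxy)-4-methoxyphenyl]-5-hydroxy-7-methoxy-6,8-dimethyl-2,3-dihydro-4H-chromen-4-one | COc1ccc([C@@H]2CC(=O)c3c(O)c(C)c(OC)c(C)c3O2)cc1OCc1ccccc1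
F5 | step 5 | (2S)-5-hydroxy-2-(3-hydroxy-4-methoxyphenyl)-7-methoxy-6,8-dimethyl-2,3-dihydro-4H-chromen-4-one | COc1ccc([C@@H]2CC(=O)c3c(O)c(C)c(OC)c(C)c3O2)cc1O
F6 | step 3 | 1-[4-methoxy-2,6-bis(methoxymethoxy)-3,5-dimethylphenyl]ethan-1-one | CC(=O)c1c(OCOC)c(C)c(OC)c(C)c1OCOC
F7 | step 3 | (E)-1-[4-methoxy-2,6-bis(methoxymethoxy)-3,5-dimethylphenyl]-3-(2,4,5-trimethoxyphenyl)prop-2-en-1-one | COCOc1c(C)c(OC)c(C)c(OCOC)c1C(=O)/C=C/c1cc(OC)c(OC)cc1OC
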